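Ring C is cut at O1–C8a and C2–C3, which reduces the flavanone to a four-atom unit C3–C4–C4a–C8a, carried as a 2-fluoroaryl methyl ketone, and a one-carbon C=O unit. The key step exploits the C4 carbonyl that sits ortho to C8a on ring A: it acidifies C3–H for a Claisen formylation and activates C8a–F for SNAr, so that one operation forges both bonds and closes ring C as a chromone. Its precursor already carries the C8 (Z)-hydroxyprenyl chain, made by a stereoretentive benzylboronate–alkenyl iodide coupling. Rhodium-catalysed asymmetric conjugate addition of ring B then sets C2 as S, and acid removes all protecting groups.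

Key step: step 8

Remark on the chemistry: the (S)-ligand in step 11 is assigned by analogy with rhodium-catalysed arylations of cyclic enones; if a model run shows the opposite sense, its antipode is used.

Step 1
Reactants: 1 1-fluoro-3,5-dimethoxybenzene
Product: 3 1-(2-fluoro-6-hydroxy-4-methoxyphenyl)ethan-1-one, via dimethoxy ketone 2 (not isolated)
Conditions: AcCl (1.2 equiv), AlCl3 (3 equiv), CH2Cl2, 0 °C → reflux
Reagents that add atoms: acetyl chloride, CC(=O)Cl
Why: Friedel–Crafts acetylation should go to the carbon para to one methoxy group and ortho to the small fluorine (the site between the two methoxy groups is the most hindered), and excess AlCl3 then cleaves only the methoxy group chelated to the new carbonyl.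

Step 2
Reactants: 3 1-(2-fluoro-6-hydroxy-4-methoxyphenyl)ethan-1-one
Product: 4 1-[2-fluoro-4-methoxy-6-(methoxymethoxy)phenyl]ethan-1-one
Conditions: NaH (1.05 equiv), MOMCl, DMF, 0 °C
Reagents that add atoms: chloromethyl methyl ether, COCCl
Why: Williamson-type O-alkylation of the sodium phenoxide masks the future 5-OH, so that no deactivating phenoxide can form in the later SNAr step.

Step 3
Reactants: 4 1-[2-fluoro-4-methoxy-6-(methoxymethoxy)phenyl]ethan-1-one
Product: 5 1-[3-bromo-2-fluoro-4-methoxy-6-(methoxymethoxy)phenyl]ethan-1-one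
Conditions: NBS (1.05 equiv), MeCN, 0 → 25 °C, dark
Reagents that add atoms: N-bromosuccinimide, O=C1CCC(=O)N1Br
Why: Electrophilic aromatic bromination should occur at C3, para to the OMOM group and ortho to OMe, and not at the more crowded carbon between the two alkoxy groups.

Step 4
Reactants: 5 1-[3-bromo-2-fluoro-4-methoxy-6-(methoxymethoxy)phenyl]ethan-1-one
Product: 6 1-[2-fluoro-4-methoxy-6-(methoxymethoxy)-3-[(4,4,5,5-tetramethyl-1,3,2-dioxaborolan-2-yl)methyl]phenyl]ethan-1-one
Conditions: CH2(Bpin)2 (1.5 equiv), Pd[P(t-Bu)3]2 (5 mol %), KOH (8 M aq., 2 equiv), 1,4-dioxane, 25 °C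
Reagents that add atoms: bis[(pinacolato)boryl]methane, CC1(C)OB(CB2OC(C)(C)C(C)(C)O2)OC1(C)C
Why: Suzuki–Miyaura monoarylation of the geminal diboronate, in which the second boryl group accelerates transmetalation of the first, so coupling stops after one C–C bond and delivers the ArCH2Bpin unit at room temperature.

Step 5
Reactants: 7 prop-2-yn-1-ol
Product: 9 (2Z)-3-iodo-2-methylprop-2-en-1-ol, via vinylmagnesium chelate 8 (not isolated)
Conditions: MeMgBr (2.5 equiv), CuI (10 mol %), THF, −10 → 25 °C; then I2, −10 °C; aqueous work-up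
Reagents that add atoms: methylmagnesium bromide, C[Mg]Br; iodine, II
Why: Copper-catalysed anti-carbomagnesiation of the propargylic alkoxide places methyl on the internal carbon and magnesium cis to the CH2O group in a five-membered chelate, and iodinolysis with retention fixes the Z geometry.

Step 6
Reactants: 6 1-[2-fluoro-4-methoxy-6-(methoxymethoxy)-3-[(4,4,5,5-tetramethyl-1,3,2-dioxaborolan-2-yl)methyl]phenyl]ethan-1-one; 9 (2Z)-3-iodo-2-methylprop-2-en-1-ol
Product: 10 1-{2-fluoro-3-[(2Z)-4-hydroxy-3-methylbut-2-en-1-yl]-4-methoxy-6-(methoxymethoxy)phenyl}ethan-1-one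
Conditions: Pd(dppf)Cl2 (5 mol %), K3PO4 (3 equiv), THF/H2O (5:1), 65 °C
Reagents that add atoms: none
Why: sp3–sp2 Suzuki–Miyaura coupling of the primary benzylic boronate with the alkenyl iodide runs with retention at the alkene carbon, so the Z geometry of 9 is transferred to the side chain and the free hydroxyl is tolerated.

Step 7
Reactants: 10 1-{2-fluoro-3-[(2Z)-4-hydroxy-3-methylbut-2-en-1-yl]-4-methoxy-6-(methoxymethoxy)phenyl}ethan-1-one
Product: 11 1-{3-[(2Z)-4-{[tert-butyl(dimethyl)silyl]oxy}-3-methylbut-2-en-1-yl]-2-fluoro-4-methoxy-6-(methoxymethoxy)phenyl}ethan-1-one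
Conditions: TBSCl, imidazole, CH2Cl2, 0 → 25 °C
Reagents that add atoms: tert-butyldimethylsilyl chloride, CC(C)(C)[Si](C)(C)Cl
Why: Silylation of the primary allylic alcohol prevents its alkoxide from competing for C8a in the base-mediated key step.

Step 8
Reactants: 11 1-{3-[(2Z)-4-{[tert-butyl(dimethyl)silyl]oxy}-3-methylbut-2-en-1-yl]-2-fluoro-4-methoxy-6-(methoxymethoxy)phenyl}ethan-1-one
Product: 13 8-[(2Z)-4-{[tert-butyl(dimethyl)silyl]oxy}-3-methylbut-2-en-1-yl]-7-methoxy-5-(methoxymethoxy)-4H-chromen-4-one, via sodium formyl enolate 12 (not isolated)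
Conditions: NaH (1.2 equiv), HCO2Et (3 equiv), THF, 0 → 25 °C; then solvent switch to DMF, 100 °C
Reagents that add atoms: ethyl formate, CCOC=O
Why: NaH converts the methyl ketone into its enolate and C3 is formylated by ethyl formate (crossed Claisen condensation, C2–C3 bond), the product resting as the chelated Z sodium enolate 12, a stabilised 1,3-dicarbonyl enolate that cannot dehydrate or fragment as an aldol adduct would. On heating in DMF the formyl-derived enolate oxygen adds to C8a, activated by the ortho C4 carbonyl, and fluoride is expelled (addition–elimination SNAr, O1–C8a bond); the closest known reaction type is the base-induced closure of 1-(2-haloaryl)-1,3-diketones to chromones and flavones. Ring C closes by a formally 6-endo-trig attack on the C8a=C4a bond, through which the charge reaches the C4 carbonyl, and loss of NaF restores the aromaticity of ring A. No stereocentre is formed: C2 emerges as an sp2 enone carbon and is left to catalyst control in step 11. The step needs O-cyclisation at C8a only, which is secured because C3 cannot reach C8a, C8a carries the only fluorine, the 5-oxygen is masked as its MOM ether so that ring A is not deactivated, and close to one equivalent of base leaves little free ethoxide to compete.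

Step 9
Reactants: 14 4-bromobenzene-1,2-diol
Product: 15 4-bromo-1,2-bis(methoxymethoxy)benzene
Conditions: MOMCl (2.5 equiv), i-Pr2NEt (3 equiv), CH2Cl2, 0 → 25 °C
Reagents that add atoms: chloromethyl methyl ether, COCCl
Why: Double O-alkylation of the catechol gives base-stable, acid-labile MOM ethers that match the ring A protecting group.

Step 10
Reactants: 15 4-bromo-1,2-bis(methoxymethoxy)benzene
Product: 18 [3,4-bis(methoxymethoxy)phenyl]boronic acid, via aryllithium 16 (not isolated), via lithium borate 17 (not isolated)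
Conditions: n-BuLi (1.05 equiv), THF, −78 °C; B(Oi-Pr)3, −78 → 0 °C; aq. NH4Cl
Reagents that add atoms: triisopropyl borate, CC(C)OB(OC(C)C)OC(C)C; water, O
Why: Bromine–lithium exchange at −78 °C is faster than MOM-directed ortho-lithiation, the aryllithium is trapped as the borate, and near-neutral hydrolysis spares the MOM ethers.

Step 11
Reactants: 13 8-[(2Z)-4-{[tert-butyl(dimethyl)silyl]oxy}-3-methylbut-2-en-1-yl]-7-methoxy-5-(methoxymethoxy)-4H-chromen-4-one; 18 [3,4-bis(methoxymethoxy)phenyl]boronic acid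
Product: 19 (2S)-2-[3,4-bis(methoxymethoxy)phenyl]-8-[(2Z)-4-{[tert-butyl(dimethyl)silyl]oxy}-3-methylbut-2-en-1-yl]-7-methoxy-5-(methoxymethoxy)-2,3-dihydro-4H-chromen-4-one
Conditions: [Rh(OH)((S)-MeO-F12-BIPHEP)]2 (3 mol % Rh), 18 (3 equiv), toluene/H2O (10:1), 30 °C (MeO-F12-BIPHEP = 6,6'-dimethoxybiphenyl-2,2'-diylbis[bis(3,4,5-trifluorophenyl)phosphine])
Reagents that add atoms: none
Why: Hayashi–Miyaura reaction on the chromone: the aryl–rhodium species inserts the C2=C3 bond from the face selected by the chiral diphosphine, which should set C2 as S, and the rhodium enolate is protonated by water under base-free conditions that neither open nor racemise the flavanone.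

Step 12
Reactants: 19 (2S)-2-[3,4-bis(methoxymethoxy)phenyl]-8-[(2Z)-4-{[tert-butyl(dimethyl)silyl]oxy}-3-methylbut-2-en-1-yl]-7-methoxy-5-(methoxymethoxy)-2,3-dihydro-4H-chromen-4-one
Product: 20 (2S)-2-(3,4-dihydroxyphenyl)-5-hydroxy-8-[(2Z)-4-hydroxy-3-methylbut-2-en-1-yl]-7-methoxy-2,3-dihydro-4H-chromen-4-one (CNP0246822.1)
Conditions: HCl (3 M aq.), MeOH/THF, 45 °C
Reagents that add atoms: none
Why: Acid-catalysed acetal exchange and silyl ether solvolysis remove the three MOM ethers and the primary TBS ether in one operation without base, so C2 should not epimerise and the Z allylic alcohol, which gives no stabilised cation, should survive.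

Compound list
1 | 1-fluoro-3,5-dimethoxybenzene | COc1cc(F)cc(OC)c1 | starting material
2 | 1-(2-fluoro-4,6-dimethoxyphenyl)ethan-1-one | CC(=O)c1c(F)cc(OC)cc1OC | intermediate (not isolated)
3 | 1-(2-fluoro-6-hydroxy-4-methoxyphenyl)ethan-1-one | CC(=O)c1c(F)cc(OC)cc1O | intermediate
4 | 1-[2-fluoro-4-methoxy-6-(methoxymethoxy)phenyl]ethan-1-one | CC(=O)c1c(F)cc(OC)cc1OCOC | intermediate
5 | 1-[3-bromo-2-fluoro-4-methoxy-6-(methoxymethoxy)phenyl]ethan-1-one | CC(=O)c1c(F)c(Br)c(OC)cc1OCOC | intermediate
6 | 1-[2-fluoro-4-methoxy-6-(methoxymethoxy)-3-[(4,4,5,5-tetramethyl-1,3,2-dioxaborolan-2-yl)methyl]phenyl]ethan-1-one | CC(=O)c1c(F)c(CB2OC(C)(C)C(C)(C)O2)c(OC)cc1OCOC | intermediate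
7 | prop-2-yn-1-ol | C#CCO | starting material
8 | bromo[(1Z)-3-(bromomagnesiooxy)-2-methylprop-1-en-1-yl]magnesium | C/C(=C/[Mg]Br)CO[Mg]Br | intermediate (not isolated)
9 | (2Z)-3-iodo-2-methylprop-2-en-1-ol | C/C(=C/I)CO | intermediate
10 | 1-{2-fluoro-3-[(2Z)-4-hydroxy-3-methylbut-2-en-1-yl]-4-methoxy-6-(methoxymethoxy)phenyl}ethan-1-one | CC(=O)c1c(F)c(C/C=C(/C)CO)c(OC)cc1OCOC | intermediate
11 | 1-{3-[(2Z)-4-{[tert-butyl(dimethyl)silyl]oxy}-3-methylbut-2-en-1-yl]-2-fluoro-4-methoxy-6-(methoxymethoxy)phenyl}ethan-1-one | CC(=O)c1c(F)c(C/C=C(/C)CO[Si](C)(C)C(C)(C)C)c(OC)cc1OCOC | intermediate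
12 | sodium (1Z)-3-{3-[(2Z)-4-{[tert-butyl(dimethyl)silyl]oxy}-3-methylbut-2-en-1-yl]-2-fluoro-4-methoxy-6-(methoxymethoxy)phenyl}-3-oxoprop-1-en-1-olate | [Na+].[O-]/C=C\C(=O)c1c(F)c(C/C=C(/C)CO[Si](C)(C)C(C)(C)C)c(OC)cc1OCOC | intermediate (not isolated)
13 | 8-[(2Z)-4-{[tert-butyl(dimethyl)silyl]oxy}-3-methylbut-2-en-1-yl]-7-methoxy-5-(methoxymethoxy)-4H-chromen-4-one | O=c1ccoc2c(C/C=C(/C)CO[Si](C)(C)C(C)(C)C)c(OC)cc(OCOC)c12 | intermediate
14 | 4-bromobenzene-1,2-diol | Oc1ccc(Br)cc1O | starting material
15 | 4-bromo-1,2-bis(methoxymethoxy)benzene | COCOc1ccc(Br)cc1OCOC | intermediate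
16 | [3,4-bis(methoxymethoxy)phenyl]lithium | [Li]c1ccc(OCOC)c(OCOC)c1 | intermediate (not isolated)
17 | lithium [3,4-bis(methoxymethoxy)phenyl]tri(propan-2-yloxy)borate | [Li+].CC(C)O[B-](OC(C)C)(OC(C)C)c1ccc(OCOC)c(OCOC)c1 | intermediate (not isolated)
18 | [3,4-bis(methoxymethoxy)phenyl]boronic acid | OB(O)c1ccc(OCOC)c(OCOC)c1 | intermediate
19 | (2S)-2-[3,4-bis(methoxymethoxy)phenyl]-8-[(2Z)-4-{[tert-butyl(dimethyl)silyl]oxy}-3-methylbut-2-en-1-yl]-7-methoxy-5-(methoxymethoxy)-2,3-dihydro-4H-chromen-4-one | COc1cc(OCOC)c2c(c1C/C=C(/C)CO[Si](C)(C)C(C)(C)C)O[C@H](c1ccc(OCOC)c(OCOC)c1)CC2=O | intermediate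
20 | (2S)-2-(3,4-dihydroxyphenyl)-5-hydroxy-8-[(2Z)-4-hydroxy-3-methylbut-2-en-1-yl]-7-methoxy-2,3-dihydro-4H-chromen-4-one | COc1cc(O)c2c(c1C/C=C(/C)CO)O[C@H](c1ccc(O)c(O)c1)CC2=O | target

Total step count: 12. Longest linear sequence: 9 steps (1, 2, 3, 4, 6, 7, 8, 11, 12).

Steps most likely to fail

Step 8 (key step). The addition–elimination at C8a may be slow, because ring A is electron-rich and C8a is flanked by the acyl group and the side chain; retro-Claisen deformylation, attack of ethoxide on C8a or loss of the silyl ether could then take over at the temperature required. The fallback sets out from 11 and comes back at 13. The fluorine is first exchanged for oxygen with a strong external O-nucleophile, 2-(methylsulfonyl)ethanol and NaH in DMF (SNAr, then β-elimination of methyl vinyl sulfone), to give the 2'-hydroxy ketone F1. Condensation with N,N-dimethylformamide dimethyl acetal in toluene at 90 °C gives the enaminone F2, and PPTS in CH2Cl2 at 40 °C closes ring C by conjugate addition of the phenol and loss of dimethylamine to give chromone 13.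

Step 11. Insertion of the hindered, electron-rich chromone into the aryl–rhodium bond may be slow or poorly face-selective, with protodeboronation of 18 and opening of the rhodium enolate to a chalcone as competing processes. The fallback sets out from 13 and comes back at 19. Racemic addition of 18 with the more reactive achiral catalyst [Rh(OH)(cod)]2 in dioxane/H2O gives the racemic flavanone F3. It is resolved kinetically by asymmetric transfer hydrogenation, using the enantiomer of RuCl(TsDPEN)(p-cymene) that reduces the 2R ketone faster, with HCO2H/Et3N in EtOAc, stopped just past half conversion. The 2R material is removed by chromatography as the cis-flavan-4-ol F4, and the unreduced 2S ketone is 19.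

Step 6. Protodeboronation of the benzylic boronate and palladium hydride-induced migration of the side-chain double bond into conjugation with ring A may erode the coupling. The fallback sets out from 6 and comes back at 11. Oxidation of the C–B bond with NaBO3·4H2O in THF/H2O gives the benzylic alcohol F5, and MsCl/Et3N/LiCl gives the benzylic chloride F6. Zinc dust and LiCl in THF give the ketone-tolerant benzylzinc chloride F7. Negishi coupling (Pd(OAc)2, SPhos, THF, 25 °C) with the silyl ether F8, made from iodide 9 with TBSCl and imidazole, gives 11 directly.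

Further compounds
F1 | step 8 | 1-{3-[(2Z)-4-{[tert-butyl(dimethyl)silyl]oxy}-3-methylbut-2-en-1-yl]-2-hydroxy-4-methoxy-6-(methoxymethoxy)phenyl}ethan-1-one | CC(=O)c1c(O)c(C/C=C(/C)CO[Si](C)(C)C(C)(C)C)c(OC)cc1OCOC
F2 | step 8 | (2E)-1-{3-[(2Z)-4-{[tert-butyl(dimethyl)silyl]oxy}-3-methylbut-2-en-1-yl]-2-hydroxy-4-methoxy-6-(methoxymethoxy)phenyl}-3-(dimethylamino)prop-2-en-1-one | CN(C)/C=C/C(=O)c1c(O)c(C/C=C(/C)CO[Si](C)(C)C(C)(C)C)c(OC)cc1OCOC
F3 | step 11 | racemic 2-[3,4-bis(methoxymethoxy)phenyl]-8-[(2Z)-4-{[tert-butyl(dimethyl)silyl]oxy}-3-methylbut-2-en-1-yl]-7-methoxy-5-(methoxymethoxy)-2,3-dihydro-4H-chromen-4-one | COc1cc(OCOC)c2c(c1C/C=C(/C)CO[Si](C)(C)C(C)(C)C)OC(c1ccc(OCOC)c(OCOC)c1)CC2=O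
F4 | step 11 | (2R,4R)-2-[3,4-bis(methoxymethoxy)phenyl]-8-[(2Z)-4-{[tert-butyl(dimethyl)silyl]oxy}-3-methylbut-2-en-1-yl]-7-methoxy-5-(methoxymethoxy)-3,4-dihydro-2H-chromen-4-ol | COc1cc(OCOC)c2c(c1C/C=C(/C)CO[Si](C)(C)C(C)(C)C)O[C@@H](c1ccc(OCOC)c(OCOC)c1)C[C@H]2O
F5 | step 6 | 1-[2-fluoro-3-(hydroxymethyl)-4-methoxy-6-(methoxymethoxy)phenyl]ethan-1-one | CC(=O)c1c(F)c(CO)c(OC)cc1OCOC
F6 | step 6 | 1-[3-(chloromethyl)-2-fluoro-4-methoxy-6-(methoxymethoxy)phenyl]ethan-1-one | CC(=O)c1c(F)c(CCl)c(OC)cc1OCOC
F7 | step 6 | [3-acetyl-2-fluoro-6-methoxy-4-(methoxymethoxy)benzyl]zinc chloride | CC(=O)c1c(F)c(C[Zn]Cl)c(OC)cc1OCOC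
F8 | step 6 | tert-butyl{[(2Z)-3-iodo-2-methylprop-2-en-1-yl]oxy}dimethylsilane | C/C(=C/I)CO[Si](C)(C)C(C)(C)C
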